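**Plan**

Numbering follows the germacrane skeleton: ring C1–C10, C14 on C10, C15 on C4, lactone carbons C11–C13, lactone oxygen on C6. Retrosynthesis cuts the C15 acetate and C14 methacrylate C–O bonds, then the two lactone bonds O–C6 and C11–C7 together, then C7–C8 of the ten-membered ring, then C1=C10 (olefination) and C3–C4 (cross-coupling).
Enabling feature: the lactone oxygen sits on C6, which is allylic to C4=C5 and vicinal to C7, the carbon that carries C11. The unit C4=C5–C6(O)–C7(C11) is the retron of a palladium-catalysed 1,2-carbo-oxygenation of a C4=C5–C6=C7 diene by 2-bromoacrylic acid through a C4–C5–C6 π-allyl, which builds the whole α-methylene-γ-lactone ring (O, C12, C11, C7, C6) in one operation.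
Forward: a linear ynal C8–C9–C10(C14)=C1–C2–C3–C4(C15)=C5–C6≡C7 is assembled from small pieces. The ten-membered ring is closed at C7–C8 by asymmetric intramolecular dienylzinc addition, the lactone ring is annulated last onto the ring diene, and O14, O15 and O8 are then differentiated.
Stereochemistry: C8 comes from the amino-alcohol-catalysed macrocyclisation; C7 and C6 come from C8 in the key step (peripheral attack on the trans C6=C7 bond, syn addition). C4=C5 comes from trans-hydroalumination/iodination and retentive coupling, C1=C10 from E-selective Horner–Wadsworth–Emmons olefination. Both are cis within the ring (CIP E because C14 and C15 carry oxygen).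

Key step: step 12

Assumption: (−)-DAIB (3-exo-(dimethylamino)isoborneol) is taken to deliver the alkenyl group to the Si face of the aldehyde, as it does alkyl groups from dialkylzincs; if the sense is the reverse, its enantiomer is used.

**Route**

Step 1
Reactants: 1 4-{[tert-butyl(dimethyl)silyl]oxy}but-2-yn-1-ol
Product: 3 (2Z)-4-{[tert-butyl(dimethyl)silyl]oxy}-3-iodobut-2-en-1-ol, via alkenylaluminate 2 (not isolated)
Conditions: NaAlH2(OCH2CH2OMe)2, THF, 0 °C; then I2, −78 °C → 0 °C
Reagents that add atoms: iodine, II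
Why: Hydroxyl-directed trans-hydroalumination of the propargylic alcohol places aluminium on the distal alkyne carbon cis to the carbinol carbon, and iodinolysis with retention should give the (Z)-iodoalkene, which fixes the ring-cis geometry of the later C4=C5 bond (reduction/iodination of a 2-alkyn-1-ol).

Step 2
Reactants: 3 (2Z)-4-{[tert-butyl(dimethyl)silyl]oxy}-3-iodobut-2-en-1-ol; 4 3,3-dimethoxyprop-1-ene
Product: 6 (2E)-3-({[tert-butyl(dimethyl)silyl]oxy}methyl)-6,6-dimethoxyhex-2-en-1-ol, via alkylborane 5 (not isolated)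
Conditions: 4, 9-BBN-H, THF, rt; then 3, Pd(dppf)Cl2 (5 mol %), 3 M aq. NaOH, THF, 50 °C
Reagents that add atoms: none
Why: Anti-Markovnikov hydroboration of 4 and B-alkyl Suzuki–Miyaura coupling with the alkenyl iodide, which proceeds with retention, should attach the C1–C3 chain cis to C6 without protection of the hydroxyl.

Step 3
Reactants: 6 (2E)-3-({[tert-butyl(dimethyl)silyl]oxy}methyl)-6,6-dimethoxyhex-2-en-1-ol
Product: 8 tert-butyl{[(2E)-2-(3,3-dimethoxypropyl)pent-2-en-4-yn-1-yl]oxy}dimethylsilane, via enal 7 (not isolated)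
Conditions: MnO2, THF, rt; then dimethyl (1-diazo-2-oxopropyl)phosphonate, K2CO3, MeOH, 0 °C → rt
Reagents that add atoms: dimethyl (1-diazo-2-oxopropyl)phosphonate, CC(=O)C(=[N+]=[N-])P(=O)(OC)OC
Why: Chemoselective allylic oxidation followed in the same flask by Ohira–Bestmann (Seyferth–Gilbert) homologation should turn the CH2OH group into the terminal alkyne C6≡C7, the β,β-disubstitution of enal 7 slowing conjugate addition of methanol.

Step 4
Reactants: 8 tert-butyl{[(2E)-2-(3,3-dimethoxypropyl)pent-2-en-4-yn-1-yl]oxy}dimethylsilane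
Product: 9 (4E)-4-({[tert-butyl(dimethyl)silyl]oxy}methyl)hept-4-en-6-ynal
Conditions: 10% aq. oxalic acid on SiO2, CH2Cl2, rt
Reagents that add atoms: water, O
Why: Mild heterogeneous acid hydrolysis of the dimethyl acetal (acetal deprotection) should free the C1 aldehyde and leave the primary silyl ether and the enyne untouched.

Step 5
Reactants: 10 triethyl phosphonoacetate; 11 2-bromo-1,1-dimethoxyethane
Product: 12 ethyl 2-(diethoxyphosphoryl)-4,4-dimethoxybutanoate (racemic)
Conditions: NaH, DMF, 0 °C; then 11, NaI (cat.), 80 °C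
Reagents that add atoms: none
Why: SN2 C-alkylation of the sodium salt of the phosphonoacetate (malonate-type alkylation with iodide catalysis) should install the two-carbon arm that carries C8 as a masked aldehyde.

Step 6
Reactants: 9 (4E)-4-({[tert-butyl(dimethyl)silyl]oxy}methyl)hept-4-en-6-ynal; 12 ethyl 2-(diethoxyphosphoryl)-4,4-dimethoxybutanoate
Product: 13 ethyl (2E,6E)-6-({[tert-butyl(dimethyl)silyl]oxy}methyl)-2-(2,2-dimethoxyethyl)nona-2,6-dien-8-ynoate
Conditions: 12, NaH, THF, 0 °C; then 9, 0 °C → rt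
Reagents that add atoms: none
Why: Horner–Wadsworth–Emmons olefination of the aliphatic aldehyde with the α-branched phosphonoacetate should give mainly the (2E)-enoate with the ester trans to the chain, which is the ring-cis C1=C10 geometry of the target, and the minor isomer is removed by chromatography.

Step 7
Reactants: 13 ethyl (2E,6E)-6-({[tert-butyl(dimethyl)silyl]oxy}methyl)-2-(2,2-dimethoxyethyl)nona-2,6-dien-8-ynoate
Product: 14 (2E,6E)-6-({[tert-butyl(dimethyl)silyl]oxy}methyl)-2-(2,2-dimethoxyethyl)nona-2,6-dien-8-yn-1-ol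
Conditions: i-Bu2AlH (2.2 equiv), CH2Cl2, −78 °C; aq. work-up
Reagents that add atoms: none
Why: 1,2-Reduction of the conjugated ester with i-Bu2AlH at low temperature (ester to allylic alcohol) should give the C14 alcohol while acetal, silyl ether and alkyne are inert.

Step 8
Reactants: 14 (2E,6E)-6-({[tert-butyl(dimethyl)silyl]oxy}methyl)-2-(2,2-dimethoxyethyl)nona-2,6-dien-8-yn-1-ol
Product: 15 1-({[(2E,6E)-6-({[tert-butyl(dimethyl)silyl]oxy}methyl)-2-(2,2-dimethoxyethyl)nona-2,6-dien-8-yn-1-yl]oxy}methyl)-4-methoxybenzene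
Conditions: NaH, 4-methoxybenzyl chloride, n-Bu4NI (cat.), THF/DMF, 0 °C → rt
Reagents that add atoms: 4-methoxybenzyl chloride, COc1ccc(CCl)cc1
Why: Williamson etherification of the alkoxide should give the PMB ether, which marks O14 for later release independently of the silyl ethers on O15 and O8.

Step 9
Reactants: 15 1-({[(2E,6E)-6-({[tert-butyl(dimethyl)silyl]oxy}methyl)-2-(2,2-dimethoxyethyl)nona-2,6-dien-8-yn-1-yl]oxy}methyl)-4-methoxybenzene
Product: 16 (3E,7E)-7-({[tert-butyl(dimethyl)silyl]oxy}methyl)-3-{[(4-methoxybenzyl)oxy]methyl}deca-3,7-dien-9-ynal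
Conditions: 10% aq. oxalic acid on SiO2, CH2Cl2, 0 °C → rt; used without purification
Reagents that add atoms: water, O
Why: Mild acetal hydrolysis on acid-loaded silica should release the β,γ-unsaturated aldehyde without migration of the C1=C10 bond into conjugation, and the aldehyde is used at once.

Step 10
Reactants: 16 (3E,7E)-7-({[tert-butyl(dimethyl)silyl]oxy}methyl)-3-{[(4-methoxybenzyl)oxy]methyl}deca-3,7-dien-9-ynal
Product: 19 (1R,2E,4E,8E)-5-({[tert-butyl(dimethyl)silyl]oxy}methyl)-9-{[(4-methoxybenzyl)oxy]methyl}cyclodeca-2,4,8-trien-1-ol, via dienylborane 17 (not isolated), via dienylzinc 18 (not isolated)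
Conditions: (c-C6H11)2BH, hexane, 0 °C; then slow addition to Et2Zn and (−)-DAIB (5 mol %), hexane, 0 °C, high dilution; aq. work-up
Reagents that add atoms: none
Why: Chemoselective syn-hydroboration of the terminal alkyne, boron-to-zinc transmetalation and amino-alcohol-catalysed intramolecular addition of the (E)-dienylzinc to the aldehyde (asymmetric alkenylzinc addition, known as a macrocyclisation of ω-alkynals) should close the ten-membered ring at C7–C8, fix the trans C6=C7 bond and set C8 as R by Si-face attack under control of the chiral zinc aminoalkoxide.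

Step 11
Reactants: 19 (1R,2E,4E,8E)-5-({[tert-butyl(dimethyl)silyl]oxy}methyl)-9-{[(4-methoxybenzyl)oxy]methyl}cyclodeca-2,4,8-trien-1-ol
Product: 20 tert-butyl{[(1R,2E,4E,8E)-5-({[tert-butyl(dimethyl)silyl]oxy}methyl)-9-{[(4-methoxybenzyl)oxy]methyl}cyclodeca-2,4,8-trien-1-yl]oxy}dimethylsilane
Conditions: TBSOTf, 2,6-lutidine, CH2Cl2, −78 °C
Reagents that add atoms: tert-butyldimethylsilyl triflate, CC(C)(C)[Si](C)(C)OS(=O)(=O)C(F)(F)F
Why: Silylation of the secondary allylic alcohol with the silyl triflate (silyl ether formation) should leave the diene untouched, and the bulky OTBS group is the control element for the next step.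

Step 12
Reactants: 20 tert-butyl{[(1R,2E,4E,8E)-5-({[tert-butyl(dimethyl)silyl]oxy}methyl)-9-{[(4-methoxybenzyl)oxy]methyl}cyclodeca-2,4,8-trien-1-yl]oxy}dimethylsilane; 21 2-bromoacrylic acid
Product: 22 (1(10)E,4E,6R,7S,8R)-8,15-bis{[tert-butyl(dimethyl)silyl]oxy}-14-[(4-methoxybenzyl)oxy]germacra-1(10),4,11(13)-trien-12,6-olide
Conditions: Pd(OAc)2 (10 mol %), PPh3 (20 mol %), Ag2CO3 (1.2 equiv), MeCN, 60 °C
Reagents that add atoms: none
Why: Zerovalent palladium inserts into the C–Br bond of 21, the alkenylpalladium carboxylate adds syn across the strained trans C6=C7 bond with the acrylate carbon going to C7, the less substituted diene terminus, and the resulting C4–C5–C6 π-allyl palladium is closed by the pendant carboxylate at C6 with release of zerovalent palladium. The closest known reaction type is the palladium-catalysed heteroannulation of 1,3-dienes by vinylic and aryl halides that carry an O–H or N–H group (Larock-type annulation). The only ring closed is the γ-lactone (O, C12, C11, C7, C6), formed by intramolecular C–O bond formation at the proximal allyl terminus C6 to give the five-membered ring, not at the tertiary terminus C4, which would give a seven-membered ring. C7 is set by the C8 stereocentre: in the reactive conformer the C8–OTBS bond lies in the alkene plane (inside-alkoxy arrangement, A(1,3) strain being small for a trans alkene), C9 points into the ring, and the palladium reagent attacks the peripheral face anti to C9, which should place the C7–C11 bond cis to O8 on the ring as in the target. C6 is set by C7: with silver carbonate removing bromide the carboxylate is bound to palladium and is delivered to the palladium-bearing face (inner-sphere C–O reductive elimination), so C11 and O add syn across the trans alkene and the lactone is trans-fused (6R,7S by CIP in 22, the 6R,7R arrangement of the target). The step needs site selectivity (C6=C7 over the trisubstituted C4=C5 and C1=C10 bonds), regioselectivity (C7, not C4) and the facial selectivity above; the first two follow from the lower substitution and the strain of the C6=C7 bond, and ether protection of O14 and O15 (no allylic ester and no β-acyloxy group next to the π-allyl) keeps zerovalent palladium from other pathways.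

Step 13
Reactants: 22 (1(10)E,4E,6R,7S,8R)-8,15-bis{[tert-butyl(dimethyl)silyl]oxy}-14-[(4-methoxybenzyl)oxy]germacra-1(10),4,11(13)-trien-12,6-olide
Product: 23 (1(10)E,4E,6R,7S,8R)-8,15-bis{[tert-butyl(dimethyl)silyl]oxy}-14-hydroxygermacra-1(10),4,11(13)-trien-12,6-olide
Conditions: DDQ, CH2Cl2/pH 7 buffer, 0 °C
Reagents that add atoms: none
Why: Oxidative cleavage of the PMB ether by DDQ (benzylic hydride abstraction and hydrolysis of the oxocarbenium ion) should free O14–H and leave the silyl ethers, the lactone and the alkenes intact.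

Step 14
Reactants: 23 (1(10)E,4E,6R,7S,8R)-8,15-bis{[tert-butyl(dimethyl)silyl]oxy}-14-hydroxygermacra-1(10),4,11(13)-trien-12,6-olide
Product: 24 (1(10)E,4E,6R,7S,8R)-8,15-bis{[tert-butyl(dimethyl)silyl]oxy}-14-(methacryloyloxy)germacra-1(10),4,11(13)-trien-12,6-olide
Conditions: methacryloyl chloride, Et3N, DMAP (cat.), CH2Cl2, 0 °C
Reagents that add atoms: methacryloyl chloride, CC(=C)C(Cl)=O
Why: Acylation of the primary allylic alcohol with the acid chloride under DMAP catalysis (esterification) should install the methacrylate.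

Step 15
Reactants: 24 (1(10)E,4E,6R,7S,8R)-8,15-bis{[tert-butyl(dimethyl)silyl]oxy}-14-(methacryloyloxy)germacra-1(10),4,11(13)-trien-12,6-olide
Product: 25 (1(10)E,4E,6R,7R,8R)-8,15-dihydroxy-14-(methacryloyloxy)germacra-1(10),4,11(13)-trien-12,6-olide
Conditions: HF·pyridine, pyridine/THF, 0 °C → rt
Reagents that add atoms: none
Why: Fluoride-induced cleavage of both silyl ethers under pyridine-buffered conditions (desilylation) should free O15–H and O8–H without harming the methacrylate or the α-methylene lactone.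

Step 16
Reactants: 25 (1(10)E,4E,6R,7R,8R)-8,15-dihydroxy-14-(methacryloyloxy)germacra-1(10),4,11(13)-trien-12,6-olide
Product: 26 (1(10)E,4E,6R,7R,8R)-15-acetoxy-8-hydroxy-14-(methacryloyloxy)germacra-1(10),4,11(13)-trien-12,6-olide (target)
Conditions: acetyl chloride (1.1 equiv), 2,4,6-collidine, CH2Cl2, −78 °C
Reagents that add atoms: acetyl chloride, CC(Cl)=O
Why: Collidine-mediated acetylation with one equivalent of acetyl chloride at low temperature is selective for a primary over a hindered secondary hydroxyl, so O15 should be acetylated and O8–H left free, which gives the target.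

**Compound list**

1 | 4-{[tert-butyl(dimethyl)silyl]oxy}but-2-yn-1-ol | OCC#CCO[Si](C)(C)C(C)(C)C | starting material
2 | sodium 3-({[tert-butyl(dimethyl)silyl]oxy}methyl)-2,2-bis(2-methoxyethoxy)-2,5-dihydro-1,2-oxaaluminol-2-uide (cyclic alkenylaluminate) | [Na+].COCCO[Al-]1(OCCOC)OCC=C1CO[Si](C)(C)C(C)(C)C | intermediate
3 | (2Z)-4-{[tert-butyl(dimethyl)silyl]oxy}-3-iodobut-2-en-1-ol | OC/C=C(\I)CO[Si](C)(C)C(C)(C)C | intermediate
4 | 3,3-dimethoxyprop-1-ene | C=CC(OC)OC | starting material
5 | 9-(3,3-dimethoxypropyl)-9-borabicyclo[3.3.1]nonane | COC(OC)CCB1C2CCCC1CCC2 | intermediate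
6 | (2E)-3-({[tert-butyl(dimethyl)silyl]oxy}methyl)-6,6-dimethoxyhex-2-en-1-ol | OC/C=C(\CCC(OC)OC)CO[Si](C)(C)C(C)(C)C | intermediate
7 | (2E)-3-({[tert-butyl(dimethyl)silyl]oxy}methyl)-6,6-dimethoxyhex-2-enal | O=C/C=C(\CCC(OC)OC)CO[Si](C)(C)C(C)(C)C | intermediate
8 | tert-butyl{[(2E)-2-(3,3-dimethoxypropyl)pent-2-en-4-yn-1-yl]oxy}dimethylsilane | C#C/C=C(\CCC(OC)OC)CO[Si](C)(C)C(C)(C)C | intermediate
9 | (4E)-4-({[tert-butyl(dimethyl)silyl]oxy}methyl)hept-4-en-6-ynal | O=CCC/C(CO[Si](C)(C)C(C)(C)C)=C\C#C | intermediate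
10 | triethyl phosphonoacetate | CCOC(=O)CP(=O)(OCC)OCC | starting material
11 | 2-bromo-1,1-dimethoxyethane | COC(CBr)OC | starting material
12 | ethyl 2-(diethoxyphosphoryl)-4,4-dimethoxybutanoate (racemic) | CCOC(=O)C(CC(OC)OC)P(=O)(OCC)OCC | intermediate
13 | ethyl (2E,6E)-6-({[tert-butyl(dimethyl)silyl]oxy}methyl)-2-(2,2-dimethoxyethyl)nona-2,6-dien-8-ynoate | CCOC(=O)/C(CC(OC)OC)=C/CC/C(CO[Si](C)(C)C(C)(C)C)=C\C#C | intermediate
14 | (2E,6E)-6-({[tert-butyl(dimethyl)silyl]oxy}methyl)-2-(2,2-dimethoxyethyl)nona-2,6-dien-8-yn-1-ol | OC/C(CC(OC)OC)=C/CC/C(CO[Si](C)(C)C(C)(C)C)=C\C#C | intermediate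
15 | 1-({[(2E,6E)-6-({[tert-butyl(dimethyl)silyl]oxy}methyl)-2-(2,2-dimethoxyethyl)nona-2,6-dien-8-yn-1-yl]oxy}methyl)-4-methoxybenzene | COc1ccc(COC/C(CC(OC)OC)=C/CC/C(CO[Si](C)(C)C(C)(C)C)=C\C#C)cc1 | intermediate
16 | (3E,7E)-7-({[tert-butyl(dimethyl)silyl]oxy}methyl)-3-{[(4-methoxybenzyl)oxy]methyl}deca-3,7-dien-9-ynal | O=CC/C(COCc1ccc(OC)cc1)=C\CC/C(CO[Si](C)(C)C(C)(C)C)=C\C#C | intermediate
17 | dicyclohexyl[(1E,3E,7E)-4-({[tert-butyl(dimethyl)silyl]oxy}methyl)-8-{[(4-methoxybenzyl)oxy]methyl}-10-oxodeca-1,3,7-trien-1-yl]borane | O=CC/C(COCc1ccc(OC)cc1)=C\CC/C(CO[Si](C)(C)C(C)(C)C)=C\C=C\B(C1CCCCC1)C1CCCCC1 | intermediate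
18 | ethyl[(1E,3E,7E)-4-({[tert-butyl(dimethyl)silyl]oxy}methyl)-8-{[(4-methoxybenzyl)oxy]methyl}-10-oxodeca-1,3,7-trien-1-yl]zinc | O=CC/C(COCc1ccc(OC)cc1)=C\CC/C(CO[Si](C)(C)C(C)(C)C)=C\C=C\[Zn]CC | intermediate
19 | (1R,2E,4E,8E)-5-({[tert-butyl(dimethyl)silyl]oxy}methyl)-9-{[(4-methoxybenzyl)oxy]methyl}cyclodeca-2,4,8-trien-1-ol (ring bonds: trans at C2=C3, cis at C4=C5 and C8=C9) | C1/C(CO[Si](C)(C)C(C)(C)C)=C\C=C\[C@H](O)C/C(COCc2ccc(OC)cc2)=C\C1 | intermediate
20 | tert-butyl{[(1R,2E,4E,8E)-5-({[tert-butyl(dimethyl)silyl]oxy}methyl)-9-{[(4-methoxybenzyl)oxy]methyl}cyclodeca-2,4,8-trien-1-yl]oxy}dimethylsilane | C1/C(CO[Si](C)(C)C(C)(C)C)=C\C=C\[C@H](O[Si](C)(C)C(C)(C)C)C/C(COCc2ccc(OC)cc2)=C\C1 | intermediate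
21 | 2-bromoacrylic acid | OC(=O)C(Br)=C | starting material
22 | (1(10)E,4E,6R,7S,8R)-8,15-bis{[tert-butyl(dimethyl)silyl]oxy}-14-[(4-methoxybenzyl)oxy]germacra-1(10),4,11(13)-trien-12,6-olide | COc1ccc(COC/C2=C/CC/C(CO[Si](C)(C)C(C)(C)C)=C\[C@H]3OC(=O)C(=C)[C@@H]3[C@H](O[Si](C)(C)C(C)(C)C)C2)cc1 | intermediate
23 | (1(10)E,4E,6R,7S,8R)-8,15-bis{[tert-butyl(dimethyl)silyl]oxy}-14-hydroxygermacra-1(10),4,11(13)-trien-12,6-olide | OC/C1=C/CC/C(CO[Si](C)(C)C(C)(C)C)=C\[C@H]2OC(=O)C(=C)[C@@H]2[C@H](O[Si](C)(C)C(C)(C)C)C1 | intermediate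
24 | (1(10)E,4E,6R,7S,8R)-8,15-bis{[tert-butyl(dimethyl)silyl]oxy}-14-(methacryloyloxy)germacra-1(10),4,11(13)-trien-12,6-olide | C=C(C)C(=O)OC/C1=C/CC/C(CO[Si](C)(C)C(C)(C)C)=C\[C@H]2OC(=O)C(=C)[C@@H]2[C@H](O[Si](C)(C)C(C)(C)C)C1 | intermediate
25 | (1(10)E,4E,6R,7R,8R)-8,15-dihydroxy-14-(methacryloyloxy)germacra-1(10),4,11(13)-trien-12,6-olide | C=C(C)C(=O)OC/C1=C/CC/C(CO)=C\[C@H]2OC(=O)C(=C)[C@@H]2[C@H](O)C1 | intermediate
26 | (1(10)E,4E,6R,7R,8R)-15-acetoxy-8-hydroxy-14-(methacryloyloxy)germacra-1(10),4,11(13)-trien-12,6-olide | C=C(C)C(=O)OC/C1=C/CC/C(COC(C)=O)=C\[C@H]2OC(=O)C(=C)[C@@H]2[C@H](O)C1 | target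

**Count and risks**

Total step count: 16. Longest linear sequence: 15 steps (steps 1–4 and 6–16); step 5 prepares the phosphonate 12.

Steps most likely to fail:

1. Step 12. Carbopalladation may take place on the other face of the C6=C7 bond, the π-allyl may be captured by the carboxylate anti to palladium (cis-fused lactone), insertion may occur at C4, or β-hydride elimination may outrun ring closure. The fallback sets out from 20 and uses an oxidative radical lactone annulation instead. Mn(OAc)3·2H2O and KO2CCH2CO2Et in AcOH/MeCN at 50 °C should add the malonyl radical to C7 and, after oxidation to the allyl cation, close the ring at C6 to give the 11-(ethoxycarbonyl)-13-nor lactone F1 (mixture at C11). LiOH in aqueous THF followed by acidification should give the 11-carboxy lactone F2. Decarboxylative methylenation with aqueous formaldehyde and Et2NH (Mannich reaction with loss of CO2) should then give 22, where the fallback comes back to the route.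

2. Step 10. Intermolecular addition (oligomerisation) may outrun closure of the strained medium ring, the borane may reduce the aldehyde, or face discrimination at C8 may be poor. The fallback sets out from 15. Hydrozirconation with Cp2Zr(H)Cl and iodinolysis with I2 should give the (E)-dienyl iodide F3, and acetal hydrolysis as in step 9 the iodo aldehyde F4. Nozaki–Hiyama–Kishi macrocyclisation (CrCl2, NiCl2 cat., DMSO/THF, high dilution) should give the racemic ring alcohol F5, and Dess–Martin oxidation the ring dienone F6. Corey–Bakshi–Shibata reduction with the (S)-methyl oxazaborolidine and BH3·SMe2 should then give 19, where the fallback comes back to the route.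

3. Step 3. Methoxide may add to enal 7 in a conjugate sense, or reversible addition may equilibrate the C4=C5 geometry before the homologation. The fallback sets out from 6: oxidation with MnO2 alone and isolation of enal 7, then Corey–Fuchs olefination (CBr4, PPh3, CH2Cl2, 0 °C) to the 1,1-dibromodiene F7, then n-BuLi (2.2 equiv, THF, −78 °C) and aqueous quench, which should give 8, where the fallback comes back to the route.

Further compounds
F1 | step 12 | 11-(ethoxycarbonyl)-13-nor analogue of 22 (α-ethoxycarbonyl lactone, mixture at C11) | COc1ccc(COC/C2=C/CC/C(CO[Si](C)(C)C(C)(C)C)=C\[C@H]3OC(=O)C(C(=O)OCC)[C@@H]3[C@H](O[Si](C)(C)C(C)(C)C)C2)cc1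
F2 | step 12 | 11-carboxy-13-nor analogue of 22 (α-carboxy lactone, mixture at C11) | COc1ccc(COC/C2=C/CC/C(CO[Si](C)(C)C(C)(C)C)=C\[C@H]3OC(=O)C(C(O)=O)[C@@H]3[C@H](O[Si](C)(C)C(C)(C)C)C2)cc1
F3 | step 10 | 1-({[(2E,6E,8E)-6-({[tert-butyl(dimethyl)silyl]oxy}methyl)-2-(2,2-dimethoxyethyl)-9-iodonona-2,6,8-trien-1-yl]oxy}methyl)-4-methoxybenzene | COc1ccc(COC/C(CC(OC)OC)=C/CC/C(CO[Si](C)(C)C(C)(C)C)=C\C=C\I)cc1
F4 | step 10 | (3E,7E,9E)-7-({[tert-butyl(dimethyl)silyl]oxy}methyl)-10-iodo-3-{[(4-methoxybenzyl)oxy]methyl}deca-3,7,9-trienal | O=CC/C(COCc1ccc(OC)cc1)=C\CC/C(CO[Si](C)(C)C(C)(C)C)=C\C=C\I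
F5 | step 10 | racemic (2E,4E,8E)-5-({[tert-butyl(dimethyl)silyl]oxy}methyl)-9-{[(4-methoxybenzyl)oxy]methyl}cyclodeca-2,4,8-trien-1-ol | C1/C(CO[Si](C)(C)C(C)(C)C)=C\C=C\C(O)C/C(COCc2ccc(OC)cc2)=C\C1
F6 | step 10 | (2E,4E,8E)-5-({[tert-butyl(dimethyl)silyl]oxy}methyl)-9-{[(4-methoxybenzyl)oxy]methyl}cyclodeca-2,4,8-trien-1-one | C1/C(CO[Si](C)(C)C(C)(C)C)=C\C=C\C(=O)C/C(COCc2ccc(OC)cc2)=C\C1
F7 | step 3 | tert-butyl{[(2E)-5,5-dibromo-2-(3,3-dimethoxypropyl)penta-2,4-dien-1-yl]oxy}dimethylsilane | BrC(Br)=C/C=C(\CCC(OC)OC)CO[Si](C)(C)C(C)(C)C
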